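(Readings and results are simulated for an exercise, and the scatter is random.)

**Examiner:** The dusk run reads Q at 79% by 20.0 d, yet E was half of the charge. Where did the extra Q come from?

in all of them: E 0.12 M; X 0.12 M

|  | G | remark | time |
|---|---|---|---|
| noon | 0.32 M (fed, over 40 h) | run made earlier |  |
| dusk | 0.72 M (fed, over 40 h) | run made earlier |  |
| flask | 0.480 M (fed, over 40 h) |  | 15 d |

| run | time / d | E / % | Q / % |
|---|---|---|---|
| noon | 1.25 | 14 | 43 |
| noon | 2.50 | 12 | 62 |
| noon | 4.00 | 18 | 66 |
| noon | 6.00 | 14 | 63 |
| noon | 10.0 | 18 | 64 |
| noon | 20.0 | 12 | 66 |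
| dusk | 1.25 | 8 | 59 |
| dusk | 2.50 | 8 | 74 |
| dusk | 4.00 | 8 | 73 |
| dusk | 6.00 | 13 | 76 |
| dusk | 10.0 | 8 | 77 |
| dusk | 20.0 | 9 | 79 |

(standard deviation of a reading: 2 percentage points)

- G is single-handed; E and X are mirror images of each other, charged as a racemate, each of them at the stated concentration
- the handed part of G does not stay in what it makes, so the products of the two hands are mirror images too

1. share of the E and X together used up at 15 d
2. Q at 15 d, in percent of the E and X together charged
3. X at 15 d, in percent of the E and X together charged

**Candidate:** Q exceeds that share, so X must pass into E, which is a dynamic kinetic resolution. Mirror images have equal energy, so that exchange ends with E and X equal.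

**Examiner:** Is 15 d late enough to be on the plateau?

**Candidate:** From 4.00 d on, noon Q reads between 63% and 66% and dusk Q between 73% and 79%, against a scatter of 2 percentage points. I take both as plateaus, although dusk Q may still be creeping up, and 15 d is later. So I need one plateau value of E, and conversion is what two such amounts leave.

**Examiner:** How does that value depend on G?

**Candidate:** Averaging the last four readings, E reads 15.5% in the noon run and 9.50% in the dusk run. I define the dose exponent, the power of the G charge by which plateau E falls, and read it as 0.604. For 0.480 M of G, my reckoning gives E and X at 12.1% each and conversion 75.8%. Q reads 64.8% and 76.2%, and the two runs leave on average 4.5 points unaccounted for. Taking that off my conversion gives Q 71.2%.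

**Examiner:** Two points always give a power. What tests it?

**Candidate:** Nothing yet. The G charge of this flask lies between those of the runs, so this is an interpolation, and a charge outside them is the test.

The forecast says conversion 76%, Q 70.5% and X 12%, with “E and X should then equilibrate to equal amounts.” It rests on the same two runs as my reckoning, so their closeness is no check. My Q stands 0.70 points above the forecast's.

The flask gives conversion 74.9%, Q 73.6% and X 12.6%.

    2 G → D (k = 0.00780 M⁻¹ min⁻¹)
    E ⇌ X (k = 4.20 × 10⁻⁴ min⁻¹)
    G → L (k = 2.10 × 10⁻⁴ min⁻¹)
    G + X → Z (k = 1.50 × 10⁻⁴ M⁻¹ min⁻¹)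
    G + E → Q (k = 0.0190 M⁻¹ min⁻¹)
    G → J (k = 1.40 × 10⁻⁷ min⁻¹)

The dose exponent gave X 12.1% here. For the neighbour flask with 0.12 M of G, a charge below both runs, it gives X 28.0%, and that neighbour flask holds X 30.9%. This flask has come to rest: G, the limiting reagent, stands at 0% at 15.0 d, with E 12.6% and X 12.6%. Ten times the time, 150 d, leaves conversion at 74.9%, Q at 73.6% and X at 12.6%.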